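## Retrosynthetic overview

- The strategy rests on one feature of the target: ring atoms C3–C4–C5 sit at the oxidation level of a 1,3-dielectrophile whose C3 (the carbon bearing the C23 chain) is a fatty acyl carbon, and N1–C2–CHO is a glycine unit.
- The C2 formyl group is traced back through the 2-hydroxymethyl pyrrole to the methyl pyrrole-2-carboxylate (glycine carboxyl carbon = formyl carbon).
- The pyrrole ring, the only ring, is disconnected at N1–C5 and C2–C3 into hexacos-1-yn-3-one and glycine methyl ester (conjugate amination, then aldol condensation).
- The ynone is traced back to the N-methoxy-N-methylamide of tetracosanoic acid and ethynylmagnesium bromide; the acyl carbon of the C24 acid becomes C3, so the odd C23 chain needs no adjustment.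

Key step: step 3

Remark: the alkyl string of the target is read as an unbranched tricosyl (C23) chain; the target has no stereocentre, so no stereocontrol is needed.

## Route

Step 1
Reactants: 1 tetracosanoic acid
Product: 3 N-methoxy-N-methyltetracosanamide, via N-tetracosanoylimidazole 2 (not isolated)
Conditions: carbonyldiimidazole (1.2 equiv), THF, 45 °C; then MeNH(OMe)·HCl (1.5 equiv), 45 °C to rt
Reagents that add atoms: N,O-dimethylhydroxylamine hydrochloride, CNOC.Cl
Why: Carbonyldiimidazole should convert the acid into the acyl imidazolide 2 with loss of CO2, and the hydroxylamine, freed from its salt by the liberated imidazole, should displace imidazole in an acyl substitution (Weinreb amide formation).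

Step 2
Reactants: 3 N-methoxy-N-methyltetracosanamide; 4 ethynylmagnesium bromide
Product: 6 hexacos-1-yn-3-one, via magnesium hemiaminal chelate 5 (not isolated)
Conditions: ethynylmagnesium bromide (3 equiv, 0.5 M in THF), THF, 0 °C to rt; poured into cold 1 M aq HCl
Reagents that add atoms: none
Why: In this Weinreb ketone synthesis the acetylide should add once to give the five-membered magnesium chelate 5, which holds until the quench, and the inverse acidic quench should protonate the released N,O-dimethylhydroxylamine so that it cannot add to the ynone.

Step 3
Reactants: 6 hexacos-1-yn-3-one; 7 glycine methyl ester hydrochloride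
Product: 11 methyl 3-tricosyl-1H-pyrrole-2-carboxylate, via glycine methyl ester 8 (not isolated), via Z-enaminone 9 (not isolated), via aldol adduct 10 (not isolated)
Conditions: 7 (1.3 equiv), NaOMe (1.25 equiv), MeOH, 0 °C; then 6 in THF, 0 °C to rt; then NaOMe (2 equiv), MeOH/THF, 60 °C; aq NH4Cl
Reagents that add atoms: none
Why: Free glycine methyl ester 8 should add through nitrogen to the unsubstituted alkyne terminus of 6 (aza-Michael addition, forming N1–C5) to give the secondary enaminone 9, whose Z geometry is favoured by an intramolecular N–H···O=C hydrogen bond and which can in any case equilibrate between E and Z as a vinylogous amide. NaOMe should then generate the glycinate enolate, whose alpha carbon attacks the C3 ketone carbon (forming C2–C3) to give the hydroxypyrroline 10, and base-mediated loss of water with tautomerisation should deliver the aromatic pyrrole 11. The closest known reaction type is the base-induced cyclocondensation of N-(3-oxoalkenyl)glycine esters, made from enaminones, 3-alkoxyenones or 3-oxoaldehyde equivalents and glycine esters, to pyrrole-2-carboxylates. The single ring closes in a 5-(enolexo)-exo-trig aldol mode. No stereocentre remains, since the two sp3 centres of 10 form without control and are erased on aromatisation. The step needs regioselectivity only, and the substrate secures it: an amine adds to a terminal ynone at the beta carbon, so the glycinate carbon can reach no electrophile other than the chain-bearing carbonyl, while enolisation at the chain alpha-CH2 is reversible and unproductive once aromatisation drains the equilibrium.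

Step 4
Reactants: 11 methyl 3-tricosyl-1H-pyrrole-2-carboxylate
Product: 12 (3-tricosyl-1H-pyrrol-2-yl)methanol
Conditions: LiAlH4 (3 equiv), THF, 0 °C to rt; Na2SO4·10H2O quench, filtration; crude used at once
Reagents that add atoms: none
Why: LiAlH4 should reduce the ester to the primary alcohol after the pyrrole N–H has consumed one hydride, and the low temperature and non-acidic work-up should keep the sensitive 2-(hydroxymethyl)pyrrole from over-reduction and self-condensation.

Step 5
Reactants: 12 (3-tricosyl-1H-pyrrol-2-yl)methanol
Product: 13 3-tricosyl-1H-pyrrole-2-carbaldehyde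
Conditions: activated MnO2 (15 equiv), CH2Cl2, rt; filtration through Celite
Reagents that add atoms: none
Why: Activated MnO2 should oxidise the pyrrol-2-ylmethanol, an electron-rich benzylic-type alcohol, selectively to the aldehyde, which is a stable vinylogous formamide and should not be oxidised further.

## Compound list

1 | tetracosanoic acid | CCCCCCCCCCCCCCCCCCCCCCCC(=O)O | starting material
2 | N-tetracosanoylimidazole (1-(1H-imidazol-1-yl)tetracosan-1-one) | CCCCCCCCCCCCCCCCCCCCCCCC(=O)n1ccnc1 | intermediate (not isolated)
3 | N-methoxy-N-methyltetracosanamide | CCCCCCCCCCCCCCCCCCCCCCCC(=O)N(C)OC | intermediate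
4 | ethynylmagnesium bromide | C#C[Mg]Br | starting material
5 | magnesium hemiaminal chelate (bromomagnesium 3-[methoxy(methyl)amino]hexacos-1-yn-3-olate) | CCCCCCCCCCCCCCCCCCCCCCCC(C#C)(O[Mg]Br)N(C)OC | intermediate (not isolated)
6 | hexacos-1-yn-3-one | C#CC(=O)CCCCCCCCCCCCCCCCCCCCCCC | intermediate
7 | glycine methyl ester hydrochloride | COC(=O)CN.Cl | starting material
8 | glycine methyl ester (free base) | COC(=O)CN | intermediate (not isolated)
9 | methyl N-[(1Z)-3-oxohexacos-1-en-1-yl]glycinate (Z-enaminone) | CCCCCCCCCCCCCCCCCCCCCCCC(=O)/C=C\NCC(=O)OC | intermediate (not isolated)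
10 | methyl 3-hydroxy-3-tricosyl-2,3-dihydro-1H-pyrrole-2-carboxylate (aldol adduct, mixture of racemic diastereomers) | CCCCCCCCCCCCCCCCCCCCCCCC1(O)C=CNC1C(=O)OC | intermediate (not isolated)
11 | methyl 3-tricosyl-1H-pyrrole-2-carboxylate | CCCCCCCCCCCCCCCCCCCCCCCc1cc[nH]c1C(=O)OC | intermediate
12 | (3-tricosyl-1H-pyrrol-2-yl)methanol | CCCCCCCCCCCCCCCCCCCCCCCc1cc[nH]c1CO | intermediate
13 | 3-tricosyl-1H-pyrrole-2-carbaldehyde | CCCCCCCCCCCCCCCCCCCCCCCc1cc[nH]c1C=O | target

## Step count and risks

Total step count: 5. Longest linear sequence: 5 steps (from tetracosanoic acid 1).

Steps most likely to fail: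

1. Step 3. The ring closure may stall at the enaminone stage, because the vinylogous amide carbonyl is a weak electrophile and N–H deprotonation competes with enolate formation. The free amino ester may also self-condense, or the terminal ynone oligomerise, before amination is complete. The fallback builds the same pyrrole ester by a Barton–Zard synthesis. It sets out from Weinreb amide 3, which is reduced with LiAlH4 in THF at −78 to 0 °C to tetracosanal F1. Henry addition of nitromethane with catalytic DBU should give racemic 1-nitropentacosan-2-ol F2. Acetylation with Ac2O and catalytic H2SO4 at 0 °C gives 1-nitropentacosan-2-yl acetate F3. Treatment of F3 with methyl isocyanoacetate and DBU (2.2 equiv) in THF should eliminate acetic acid to (E)-1-nitropentacos-1-ene F4 in the flask. Michael addition of the isocyanoacetate anion to the chain-bearing carbon, 5-endo-dig closure onto the isocyanide carbon, loss of nitrite and tautomerisation then place the chain at C3 and the ester at C2. The fallback comes back to the route at 11.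

2. Step 4. Over-reduction may occur by loss of the aluminium alkoxide from the N-metalated hydroxymethylpyrrole (azafulvene formation followed by hydride addition). Acid-triggered self-condensation of the hydroxymethylpyrrole during work-up or handling is the second hazard. The fallback is a McFadyen–Stevens reduction, which never passes through the alcohol. It sets out from 11, which with hydrazine hydrate in refluxing ethanol/THF should give 3-tricosyl-1H-pyrrole-2-carbohydrazide F5. TsCl in pyridine at 0 °C gives N'-(4-methylbenzenesulfonyl)-3-tricosyl-1H-pyrrole-2-carbohydrazide F6. Heating F6 with Na2CO3 in ethylene glycol at 160 °C should expel sulfinate and dinitrogen and give the aldehyde. The fallback comes back at the target 13 and replaces steps 4 and 5.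

3. Step 2. The liberated N,O-dimethylhydroxylamine or excess acetylide may add in conjugate fashion to the ynone if the chelate collapses before or during the quench, and the terminal ynone may oligomerise under basic conditions. The fallback is an acylation of a silylalkyne, which involves neither a free amine nor a basic acetylide. It sets out from acid 1, which with oxalyl chloride and catalytic DMF in CH2Cl2 gives tetracosanoyl chloride F7. Bis(trimethylsilyl)acetylene and AlCl3 in CH2Cl2 at 0 °C should give 1-(trimethylsilyl)hexacos-1-yn-3-one F8 by ipso acylation. Desilylation with dilute aqueous Na2B4O7 in MeOH/THF at rt gives the terminal ynone. The fallback comes back at 6 and replaces steps 1 and 2.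

## Further compounds

F1 | step 3 | tetracosanal | CCCCCCCCCCCCCCCCCCCCCCCC=O
F2 | step 3 | 1-nitropentacosan-2-ol (racemic) | CCCCCCCCCCCCCCCCCCCCCCCC(O)C[N+](=O)[O-]
F3 | step 3 | 1-nitropentacosan-2-yl acetate (racemic) | CCCCCCCCCCCCCCCCCCCCCCCC(OC(C)=O)C[N+](=O)[O-]
F4 | step 3 | (E)-1-nitropentacos-1-ene | CCCCCCCCCCCCCCCCCCCCCCC/C=C/[N+](=O)[O-]
F5 | step 4 | 3-tricosyl-1H-pyrrole-2-carbohydrazide | CCCCCCCCCCCCCCCCCCCCCCCc1cc[nH]c1C(=O)NN
F6 | step 4 | N'-(4-methylbenzenesulfonyl)-3-tricosyl-1H-pyrrole-2-carbohydrazide | CCCCCCCCCCCCCCCCCCCCCCCc1cc[nH]c1C(=O)NNS(=O)(=O)c1ccc(C)cc1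
F7 | step 2 | tetracosanoyl chloride | CCCCCCCCCCCCCCCCCCCCCCCC(=O)Cl
F8 | step 2 | 1-(trimethylsilyl)hexacos-1-yn-3-one | C[Si](C)(C)C#CC(=O)CCCCCCCCCCCCCCCCCCCCCCC
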